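The runs are calculated with constants of no real substance.

Two runs with a scatter of 2 percentage points cannot yield the constants of the proposed steps, so something has to be frozen first.

| flask | G | remark | time |
|---|---|---|---|
| violet | 0.032 M | run made earlier |  |
| red | 0.64 M | run made earlier |  |
| epsilon | 0.050 M |  | 40 h |
| gamma | 0.19 M |  | 40 h |
| zeta | 0.10 M |  | 40 h |
| theta | 0.80 M |  | 40 h |

| run | time / h | J / % | G / % |
|---|---|---|---|
| violet | 3.00 | 44 | 53 |
| violet | 5.00 | 51 | 41 |
| violet | 8.00 | 58 | 35 |
| violet | 12.0 | 51 | 35 |
| violet | 15.0 | 57 | 35 |
| violet | 25.0 | 53 | 34 |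
| violet | 40.0 | 54 | 30 |
| red | 6.00 | 47 | 30 |
| red | 12.0 | 40 | 30 |
| red | 15.0 | 42 | 23 |
| red | 25.0 | 37 | 24 |
| red | 30.0 | 32 | 22 |
| red | 40.0 | 34 | 18 |

(standard deviation of a reading: 2 percentage points)

- in percentages every species weighs as the G in it: one E counts as two
- steps that have been proposed: G <-> J; X <-> D; J <-> X; 2 G -> E

1. the flasks put in order of amount of J, in percent of the G charged, best first, at 40 h (epsilon / gamma / zeta / theta)
2. the amount of J, in percent of the G charged of the flask you put first, at 40 h
3. the amount of J, in percent of the G charged of the flask you put last, at 40 h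

*What is nearly constant?* The ratio J/G. It reads 1.66 in violet at 8.00 h and 1.54 in red at 25.0 h. Violet levels off well before the asked time, so I treat G ⇌ J as a pre-equilibrium, with G a fixed share of the pool G + J.

*What then separates the flasks?* Of the proposed steps, the one in which two G give E is second order in G. With the share frozen and the loss of J through X set aside, the pool decays by second-order kinetics. Let W be the reciprocal of J as a fraction of the charge, and c the charge of G. At fixed time, W = a + b·c.

*And b?* From red and violet at 40 h, 1.79 L mol⁻¹ is the dilution slope b, the rise of W per unit charge of G at fixed time. The intercept a is then 1.79.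

*Doesn't the leak through X spoil that?* It stays in the line as a loss I have not separated: a and b are both read from J at 40 h, so each carries it, and b is an empirical slope for that time, not a rate constant.

*Your numbers?* Epsilon 53.1%, zeta 50.7%, gamma 46.8%, theta 31.0%.

*The weak spot?* The line rests on two single readings. Its gap between epsilon and zeta, 2.4 points, is comparable to the scatter, so the order comes from the sign of b rather than from that gap.

The forecast gives epsilon > zeta > gamma > theta, with top 54% (50.5% to 57%) and low 30% (26% to 34%). Its top lies above mine and its low below mine. Its own line: “Lower concentration gives more J.”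

The flasks stand epsilon > zeta > gamma > theta, with epsilon at 51.6% and theta at 29.7%.

    G ⇌ J (K = 1.60, k = 0.290 h⁻¹)
    X ⇌ D (K = 8.50, k = 0.00730 h⁻¹)
    J ⇌ X (K = 0.170, k = 0.0430 h⁻¹)
    2 G → E (k = 0.0920 L mol⁻¹ h⁻¹)

At 40.0 h, theta holds 46.2% as E, more than the 5.51% in epsilon. The dilution slope put 46.8% on gamma, which gives 45.0%.

A further flask, like epsilon but charged with 0.020 M of G, gets 54.8% from the same line. It gives 53.3%.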